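**Retrosynthetic overview**

1. Skeletal atoms carry eudesmane numbers (ring A = C1–C5 + C10, ring B = C5–C10, C14 = angular CH3, C15 = CH2O on C4, C11–C13 = acrylate on C7). The (Z)-p-coumarate is cut at the C15–O bond and at its aryl–alkene bond (esterification with (Z)-3-iodoacrylic acid, then Suzuki arylation), and C15 is traced back to a C4 alkenyl bromide.
2. Both carbocycles are then opened in one retro-Diels–Alder disconnection (bonds C5–C10 and C1–C2) to an open-chain (Z)-2-bromodiene/isopropenyl tetraene whose only stereocentre is C7.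
3. Enabling feature: ring A is a cyclohexene whose C3=C4 double bond lies next to the ring-fusion carbon C5, with C1 and C2 as plain CH2 groups and C10 as the methyl-bearing quaternary carbon. It is therefore the adduct of a C2=C3–C4=C5 diene and a C1=C10 isopropenyl group, and ring B (C5–C10) is just the four-carbon tether C6–C9 that carries C7.
4. The tetraene comes from (R)-limonene (C5–C14 and the C7 centre): oxidation of the isopropenyl CH3 to the ester, ozonolysis of the ring alkene (C5 aldehyde, C10 ketone), Ramirez olefination (C4), methylenation (C1) and a trans-selective vinyl coupling (C2, C3).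
5. Order of ring formation: the limonene ring is opened in step 4, so no ring exists before the key step. Step 8 closes ring B (through the C5–C10 bond) and ring A (C5–C10 plus C1–C2, the ring completed last) in one operation. The arene arrives preformed in step 11.

Key step: step 8

Remark: the eudesmane numbers are also used for the open-chain intermediates, whose atoms map one-to-one onto the target.

**Route**

Step 1
Reactants: 1 (R)-(+)-limonene
Product: 4 2-[(1R)-4-methylcyclohex-3-en-1-yl]prop-2-en-1-ol, via allyllithium 2 (not isolated), via allylboronate 3 (not isolated)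
Conditions: n-BuLi, TMEDA, hexane, 25 °C; B(OMe)3, THF, −78 to 0 °C; then H2O2, aq NaOH, 0 °C
Reagents that add atoms: hydrogen peroxide, OO
Why: Allylic lithiation: n-BuLi·TMEDA removes a proton from the isopropenyl CH3 of limonene (the later C12) to give a symmetric 2-substituted allyllithium that does not involve the stereocentre, and borylation followed by alkaline H2O2 oxidation (C–B to C–O) delivers the primary allylic alcohol.

Step 2
Reactants: 4 2-[(1R)-4-methylcyclohex-3-en-1-yl]prop-2-en-1-ol
Product: 6 2-[(1R)-4-methylcyclohex-3-en-1-yl]prop-2-enoic acid, via enal 5 (not isolated)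
Conditions: TEMPO (cat.), PhI(OAc)2, CH2Cl2, 25 °C; then NaClO2, NaH2PO4, 2-methyl-2-butene, t-BuOH/H2O, 0 to 25 °C
Reagents that add atoms: sodium chlorite, [Na+].[O-]Cl=O
Why: TEMPO/PhI(OAc)2 oxidation takes the allylic alcohol to the enal only, and the Pinnick oxidation run in the same flask with an alkene scavenger converts it into the acrylic acid without chlorination of the electron-rich ring alkene.

Step 3
Reactants: 6 2-[(1R)-4-methylcyclohex-3-en-1-yl]prop-2-enoic acid
Product: 7 methyl 2-[(1R)-4-methylcyclohex-3-en-1-yl]prop-2-enoate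
Conditions: MeI, K2CO3, DMF, 25 °C
Reagents that add atoms: iodomethane, CI
Why: SN2 O-methylation of the potassium carboxylate, a mild esterification that cannot add to or isomerize the α-methylene unit.

Step 4
Reactants: 7 methyl 2-[(1R)-4-methylcyclohex-3-en-1-yl]prop-2-enoate
Product: 9 methyl (3R)-2-methylidene-6-oxo-3-(2-oxoethyl)heptanoate, via ozonide 8 (not isolated)
Conditions: O3, CH2Cl2, −78 °C (Sudan Red 7B end point); then PPh3, −78 to 25 °C
Reagents that add atoms: ozone, [O-][O+]=O
Why: Chemoselective ozonolysis with reductive work-up: electrophilic ozone cleaves the electron-rich trisubstituted ring alkene far faster than the electron-poor acrylate (dye end point), opening the ring to the C5 aldehyde and the C10 methyl ketone without touching the C7 centre.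

Step 5
Reactants: 9 methyl (3R)-2-methylidene-6-oxo-3-(2-oxoethyl)heptanoate
Product: 10 methyl (3R)-3-(3,3-dibromoprop-2-en-1-yl)-2-methylidene-6-oxoheptanoate
Conditions: CBr4, PPh3, CH2Cl2, 0 °C
Reagents that add atoms: tetrabromomethane, BrC(Br)(Br)Br
Why: Ramirez dibromo-olefination (first half of the Corey–Fuchs sequence): Ph3P=CBr2 attacks the aldehyde at 0 °C while the methyl ketone and the ester do not react, which installs C4 as a 1,1-dibromoalkene.

Step 6
Reactants: 10 methyl (3R)-3-(3,3-dibromoprop-2-en-1-yl)-2-methylidene-6-oxoheptanoate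
Product: 11 methyl (3R)-3-(3,3-dibromoprop-2-en-1-yl)-6-methyl-2-methylidenehept-6-enoate
Conditions: Zn, CH2Br2, TiCl4, THF (pre-formed reagent), then 10 in CH2Cl2, 0 to 25 °C
Reagents that add atoms: dibromomethane, BrCBr
Why: Takai–Lombardo methylenation: the non-basic zinc–titanium methylene reagent converts the methyl ketone into the isopropenyl dienophile (C1) without enolization and is known to tolerate esters and alkenyl halides.

Step 7
Reactants: 11 methyl (3R)-3-(3,3-dibromoprop-2-en-1-yl)-6-methyl-2-methylidenehept-6-enoate; 12 tributyl(vinyl)stannane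
Product: 13 methyl (3R,5Z)-6-bromo-3-(3-methylbut-3-en-1-yl)-2-methylideneocta-5,7-dienoate
Conditions: Pd2(dba)3 (2.5 mol %), tri(2-furyl)phosphine (15 mol %), PhMe, 90 °C
Reagents that add atoms: none
Why: trans-Selective mono-Stille coupling of a 1,1-dibromoalkene: oxidative addition takes place at the less hindered C–Br bond trans to C6, so the vinyl group (C2, C3) enters trans to the chain and the (5Z)-2-bromodiene is formed, and palladium bound on that side cannot reach the acrylate for a Heck cyclization.

Step 8
Reactants: 13 methyl (3R,5Z)-6-bromo-3-(3-methylbut-3-en-1-yl)-2-methylideneocta-5,7-dienoate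
Product: 14 methyl 2-[(2R,4aS,8aR)-8-bromo-4a-methyl-1,2,3,4,4a,5,6,8a-octahydronaphthalen-2-yl]prop-2-enoate
Conditions: PhMe (0.01 M), BHT (cat.), degassed, sealed silylated glass tube, 200–210 °C
Reagents that add atoms: none
Why: A concerted, thermal [4+2] cycloaddition (type 1 intramolecular Diels–Alder reaction) between the C2=C3–C4(Br)=C5 diene and the unactivated isopropenyl dienophile C1=C10; the closest known reaction type is the thermal cyclization of 2-methyl-1,7,9-decatrienes to angularly methylated octalins, and a bromine on the diene carbon next to the tether is an established steric directing group in such reactions. Ring A is closed by the cycloaddition itself (bonds C5–C10 and C1–C2, suprafacial on both partners, six-membered), and ring B is closed in the same event by the C5–C10 bond across the four-carbon tether C6–C9 (six-membered, chair-like). C5 and C10 are set together as the trans ring fusion, because the tether sits outside on the (5Z)-diene and exo on the dienophile with the C14 methyl endo, while the alternative tether-endo (cis-fused) arrangement forces the tether against the C4 bromine. Their absolute sense is relayed from C7, whose acrylate-bearing substituent takes the equatorial position on the chair-like tether, so that the natural eudesmane pattern (5α-H, 10β-CH3, 7β side chain) should result. The step needs site selectivity against the acrylate C11=C13 and diastereoselectivity at the ring fusion: the acrylate is held only two atoms from the diene terminus and cannot reach a cycloaddition geometry, high dilution (which also keeps the α-substituted acrylate above its ceiling temperature) and BHT suppress bimolecular pathways, and the (5Z) geometry leaves no alkyl group cis to the vinyl unit, so a 1,5-hydrogen shift of the diene cannot compete.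

Step 9
Reactants: 14 methyl 2-[(2R,4aS,8aR)-8-bromo-4a-methyl-1,2,3,4,4a,5,6,8a-octahydronaphthalen-2-yl]prop-2-enoate; 15 (tributylstannyl)methanol
Product: 16 methyl 2-[(2R,4aR,8aR)-8-(hydroxymethyl)-4a-methyl-1,2,3,4,4a,5,6,8a-octahydronaphthalen-2-yl]prop-2-enoate
Conditions: Pd(PPh3)4 (10 mol %), 1,4-dioxane, 90 °C
Reagents that add atoms: none
Why: Stille coupling with transfer of the hydroxymethyl group from tin to the C4 alkenyl bromide, run after ring closure so that the alkene is endocyclic (no geometry to lose) and the equatorial acrylate on ring B cannot reach the C4–palladium bond.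

Step 10
Reactants: 16 methyl 2-[(2R,4aR,8aR)-8-(hydroxymethyl)-4a-methyl-1,2,3,4,4a,5,6,8a-octahydronaphthalen-2-yl]prop-2-enoate; 17 (2Z)-3-iodoprop-2-enoic acid
Product: 18 methyl 2-[(2R,4aR,8aR)-8-({[(2Z)-3-iodoprop-2-enoyl]oxy}methyl)-4a-methyl-1,2,3,4,4a,5,6,8a-octahydronaphthalen-2-yl]prop-2-enoate
Conditions: EDC·HCl, DMAP (10 mol %), CH2Cl2, 0 °C, dark
Reagents that add atoms: none
Why: Steglich esterification (carbodiimide, catalytic DMAP) of the primary allylic alcohol at 0 °C in the dark, conditions under which (Z)-3-iodoacrylic acid is known to be acylated onto alcohols with its geometry intact.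

Step 11
Reactants: 18 methyl 2-[(2R,4aR,8aR)-8-({[(2Z)-3-iodoprop-2-enoyl]oxy}methyl)-4a-methyl-1,2,3,4,4a,5,6,8a-octahydronaphthalen-2-yl]prop-2-enoate; 19 (4-hydroxyphenyl)boronic acid
Product: 20 methyl 2-[(2R,4aR,8aR)-8-({[(2Z)-3-(4-hydroxyphenyl)prop-2-enoyl]oxy}methyl)-4a-methyl-1,2,3,4,4a,5,6,8a-octahydronaphthalen-2-yl]prop-2-enoate
Conditions: PdCl2(dppf) (5 mol %), NaHCO3, THF/H2O, 25–40 °C, dark
Reagents that add atoms: none
Why: Suzuki–Miyaura coupling of the (Z)-β-iodoacrylate, which proceeds with retention of alkene geometry; oxidative addition into the C–I bond near room temperature is much faster than ionization of the allylic C15–O ester, and the weak base keeps the phenol largely un-ionized and both esters intact.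

**Compound list**

1 | (R)-(+)-limonene, (4R)-1-methyl-4-(prop-1-en-2-yl)cyclohex-1-ene | CC1=CC[C@@H](CC1)C(C)=C | starting material
2 | {2-[(1R)-4-methylcyclohex-3-en-1-yl]prop-2-en-1-yl}lithium | CC1=CC[C@@H](CC1)C(=C)C[Li] | intermediate
3 | dimethyl {2-[(1R)-4-methylcyclohex-3-en-1-yl]prop-2-en-1-yl}boronate | CC1=CC[C@@H](CC1)C(=C)CB(OC)OC | intermediate
4 | 2-[(1R)-4-methylcyclohex-3-en-1-yl]prop-2-en-1-ol | CC1=CC[C@@H](CC1)C(=C)CO | intermediate
5 | 2-[(1R)-4-methylcyclohex-3-en-1-yl]prop-2-enal | CC1=CC[C@@H](CC1)C(=C)C=O | intermediate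
6 | 2-[(1R)-4-methylcyclohex-3-en-1-yl]prop-2-enoic acid | CC1=CC[C@@H](CC1)C(=C)C(=O)O | intermediate
7 | methyl 2-[(1R)-4-methylcyclohex-3-en-1-yl]prop-2-enoate | CC1=CC[C@@H](CC1)C(=C)C(=O)OC | intermediate
8 | methyl 2-[(4R)-1-methyl-7,8,9-trioxabicyclo[4.2.1]nonan-4-yl]prop-2-enoate (secondary ozonide of 7, bridgehead centres as formed) | CC12CC[C@H](CC(O1)OO2)C(=C)C(=O)OC | intermediate
9 | methyl (3R)-2-methylidene-6-oxo-3-(2-oxoethyl)heptanoate | O=CC[C@@H](CCC(C)=O)C(=C)C(=O)OC | intermediate
10 | methyl (3R)-3-(3,3-dibromoprop-2-en-1-yl)-2-methylidene-6-oxoheptanoate | BrC(Br)=CC[C@@H](CCC(C)=O)C(=C)C(=O)OC | intermediate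
11 | methyl (3R)-3-(3,3-dibromoprop-2-en-1-yl)-6-methyl-2-methylidenehept-6-enoate | BrC(Br)=CC[C@@H](CCC(C)=C)C(=C)C(=O)OC | intermediate
12 | tributyl(vinyl)stannane | C=C[Sn](CCCC)(CCCC)CCCC | starting material
13 | methyl (3R,5Z)-6-bromo-3-(3-methylbut-3-en-1-yl)-2-methylideneocta-5,7-dienoate | C=C/C(Br)=C/C[C@@H](CCC(C)=C)C(=C)C(=O)OC | intermediate
14 | methyl 2-[(2R,4aS,8aR)-8-bromo-4a-methyl-1,2,3,4,4a,5,6,8a-octahydronaphthalen-2-yl]prop-2-enoate | C=C(C(=O)OC)[C@@H]1CC[C@@]2(C)CCC=C(Br)[C@@H]2C1 | intermediate
15 | (tributylstannyl)methanol | OC[Sn](CCCC)(CCCC)CCCC | starting material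
16 | methyl 2-[(2R,4aR,8aR)-8-(hydroxymethyl)-4a-methyl-1,2,3,4,4a,5,6,8a-octahydronaphthalen-2-yl]prop-2-enoate | C=C(C(=O)OC)[C@@H]1CC[C@@]2(C)CCC=C(CO)[C@@H]2C1 | intermediate
17 | (2Z)-3-iodoprop-2-enoic acid | OC(=O)/C=C\I | starting material
18 | methyl 2-[(2R,4aR,8aR)-8-({[(2Z)-3-iodoprop-2-enoyl]oxy}methyl)-4a-methyl-1,2,3,4,4a,5,6,8a-octahydronaphthalen-2-yl]prop-2-enoate | C=C(C(=O)OC)[C@@H]1CC[C@@]2(C)CCC=C(COC(=O)/C=C\I)[C@@H]2C1 | intermediate
19 | (4-hydroxyphenyl)boronic acid | OB(O)c1ccc(O)cc1 | starting material
20 | methyl 2-[(2R,4aR,8aR)-8-({[(2Z)-3-(4-hydroxyphenyl)prop-2-enoyl]oxy}methyl)-4a-methyl-1,2,3,4,4a,5,6,8a-octahydronaphthalen-2-yl]prop-2-enoate | C=C(C(=O)OC)[C@@H]1CC[C@@]2(C)CCC=C(COC(=O)/C=C\c3ccc(O)cc3)[C@@H]2C1 | target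

Total step count: 11. Longest linear sequence: 11 steps (1 to 20); compounds 12, 15, 17 and 19 are purchased.

**Steps most likely to fail**

Step 8 (cycloaddition). The unactivated 1,1-disubstituted dienophile may react so slowly that thermal pathways of the free acrylate win before ring closure is complete. These are a Cope rearrangement of the C13=C11–C7–C6–C5=C4 1,5-diene, ene reactions and bimolecular cycloaddition. The fallback carries the acrylate in a masked, saturated form; it sets out from 13 and comes back at 14. Conjugate addition of thiophenol (PhSH, Et3N cat., MeOH, 25 °C) should give methyl (3R,5Z)-6-bromo-3-(3-methylbut-3-en-1-yl)-2-[(phenylsulfanyl)methyl]octa-5,7-dienoate F1 (both C2 epimers). F1 has neither a 1,5-diene nor an enophile and can be cyclized under more forcing conditions (1,2-dichlorobenzene, 230–250 °C) to methyl 2-[(2R,4aS,8aR)-8-bromo-4a-methyl-1,2,3,4,4a,5,6,8a-octahydronaphthalen-2-yl]-3-(phenylsulfanyl)propanoate F2. NaIO4 (MeOH/H2O, 0 °C) should oxidize sulfur only, to methyl 3-(benzenesulfinyl)-2-[(2R,4aS,8aR)-8-bromo-4a-methyl-1,2,3,4,4a,5,6,8a-octahydronaphthalen-2-yl]propanoate F3. Sulfoxide syn-elimination (PhMe, 110 °C, CaCO3) then restores the α-methylene ester and returns to 14.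

Step 9 (hydroxymethylation). Transfer of the sp3 hydroxymethyl group from tin to the hindered, α-branched cycloalkenylpalladium intermediate may be slow, so that protodebromination and catalyst decay take over. The fallback brings in C15 as carbon monoxide and then reduces it; it sets out from 14 and comes back at 16. Reductive carbonylation (CO/H2, Pd(OAc)2, di(1-adamantyl)-n-butylphosphine, TMEDA, PhMe, 100 °C) should give methyl 2-[(2R,4aR,8aR)-8-formyl-4a-methyl-1,2,3,4,4a,5,6,8a-octahydronaphthalen-2-yl]prop-2-enoate F4. Luche reduction (NaBH4, CeCl3·7H2O, MeOH, −78 °C) reduces the enal 1,2-selectively and leaves the acrylate ester alone, giving 16.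

Step 11 (arylation). Three processes may erode the product: Z-to-E isomerization of the β-iodoacrylate or the cinnamate under palladium, ionization of the allylic C15–O ester by zerovalent palladium, and addition–elimination of phenoxide on the β-iodoacrylate. The fallback makes the aryl–alkene bond before the ester bond; it sets out from 17 and 19 (with alcohol 16) and comes back at 20. Suzuki–Miyaura coupling on the free acid as its carboxylate (PdCl2(dppf), K2CO3, THF/H2O, 25 °C) should give (2Z)-3-(4-hydroxyphenyl)prop-2-enoic acid F5. Mitsunobu esterification of 16 with this acid (PPh3, DIAD, THF, 0 °C, dark) then gives 20 directly, the carboxylic acid reacting in preference to the phenol and no palladium meeting the allylic ester.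

Further compounds
F1 | step 8 | methyl (3R,5Z)-6-bromo-3-(3-methylbut-3-en-1-yl)-2-[(phenylsulfanyl)methyl]octa-5,7-dienoate (both C2 epimers) | C=C/C(Br)=C/C[C@@H](CCC(C)=C)C(CSc1ccccc1)C(=O)OC
F2 | step 8 | methyl 2-[(2R,4aS,8aR)-8-bromo-4a-methyl-1,2,3,4,4a,5,6,8a-octahydronaphthalen-2-yl]-3-(phenylsulfanyl)propanoate (both C2 epimers of the propanoate) | COC(=O)C(CSc1ccccc1)[C@@H]1CC[C@@]2(C)CCC=C(Br)[C@@H]2C1
F3 | step 8 | methyl 3-(benzenesulfinyl)-2-[(2R,4aS,8aR)-8-bromo-4a-methyl-1,2,3,4,4a,5,6,8a-octahydronaphthalen-2-yl]propanoate (mixture of diastereomers) | COC(=O)C(CS(=O)c1ccccc1)[C@@H]1CC[C@@]2(C)CCC=C(Br)[C@@H]2C1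
F4 | step 9 | methyl 2-[(2R,4aR,8aR)-8-formyl-4a-methyl-1,2,3,4,4a,5,6,8a-octahydronaphthalen-2-yl]prop-2-enoate | C=C(C(=O)OC)[C@@H]1CC[C@@]2(C)CCC=C(C=O)[C@@H]2C1
F5 | step 11 | (2Z)-3-(4-hydroxyphenyl)prop-2-enoic acid | OC(=O)/C=C\c1ccc(O)cc1
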